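## Analysis of the target

Cudraphenone D (C23H26O5) is a benzophenone with no stereocentre: two benzene rings joined through one ketone. Ring A is 1,2,3-trisubstituted, with the ketone on C1, a 3-methylbut-2-en-1-yl (prenyl) chain on C2 and a hydroxyl on C3; C4, C5 and C6 carry hydrogen. Ring B is an acylphloroglucinol with hydroxyls on C2′, C4′ and C6′ and a second prenyl chain on C3′, which breaks the symmetry of that ring. The sensitive functions are the two trisubstituted alkenes, each next to a free phenol and so prone to close to a 2,2-dimethylchroman under acid, and the oxidisable phloroglucinol ring. The ketone is also crowded, with two ortho substituents on one side and one on the other. The hard part is ring A: the prenyl group sits between the acyl carbon and the hydroxyl, the most hindered site and not the one electrophilic prenylation of a 3-hydroxybenzophenone would choose (C4 and C6 are open). A second problem is placing exactly one prenyl group on ring B. The strategy rests on reading C3(OH)–C2(CH2R)–C1(acyl) as a ketone, its α-carbon and the carbonyl that α-carbon has condensed with, while C4–C6 bear only hydrogen. C5–C4–C3–C2 can then come from a terminal alkynone H–C≡C–C(=O)–CH2R and C6–C1 from the CH3–C(=O) end of an aryl 1,2-diketone.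

## Retrosynthetic reasoning

**22 to 21.** The last operation should only release the three ring B phenols, so 22 is traced to the tris-MOM ether 21, which already carries both prenyl chains. Cutting the ring B C3′–prenyl bond last, by alkylating a deprotected acylphloroglucinol, was not adopted. Such an ambident polyphenolate cannot distinguish mono- from dialkylation or C from O, and the loss would fall on the most advanced intermediate. The acetal groups tolerate organolithium reagents and base, direct ortho-metalation, and leave under dilute acid.

**21 to 11 and 17 (key disconnection).** Ring A is cut at C5–C6 and C1–C2. Cutting the ketone–ring A bond instead would require the contiguous acyl/prenyl/oxygen pattern to be built first on an existing benzene ring. Cutting the C2–prenyl bond would require alkylation at the most hindered ring position. The chosen cut makes ring A from open-chain pieces: C6 and C1 from diketone 11, and C5, C4, C3, C2 plus the whole prenyl chain from alkynone 17. Two C–C bonds and the ring are formed in one flask, and the substitution pattern follows from atom mapping. The alkyne supplies the unsaturation needed for the phenol oxidation level. In the forward direction 11 must act as carbon donor through its methyl group toward the terminus of 17 (giving 18). The ketone enolate of 18 must then attack the inner carbonyl (giving 19), and dehydration and enolisation (through 20) must give 21.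

**11 to 10 to 8.** The diketone is taken back by functional-group change at the α-carbon: the C=O of 11 to the C–OH of 10, and the C–O bond of 10 to the C–H of ethyl ketone 8. Ketone 8 can enolise in one direction only (enolate 9), so the oxygen can enter only where it is wanted. An ethyl ketone is also much easier to attach to a hindered aryl nucleophile than a pyruvoyl unit.

**8 to 5 and 6; 5 to 2 and 3; 2 to 1.** Both carbon substituents of ring B are attached by cutting aryl–carbon bonds flanked by two acetal oxygens. The acyl bond of 8 leads to aryllithium 7 and amide 6, and the prenyl bond of 5 leads to aryllithium 4 and bromide 3. The prenyl group goes on first, because no metalation is possible once the ketone is present. In 5 the two remaining ring hydrogens are equivalent and each lies between two acetal oxygens, so the second metalation can give only 7. Ring B therefore receives exactly one prenyl group at a defined position. Ether 2 comes from phloroglucinol 1 by O-alkylation.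

**17 to 15 and 16; 15 to 14; 14 to 12 and 13.** The acyl–alkynyl bond of 17 is cut to Weinreb amide 15 and ethynyl Grignard reagent 16, and 15 comes from ester 14. In 14 the C2–C3 bond is cut by a [3,3] shift back to the tertiary allylic alcohol 12 and orthoester 13. The rearrangement creates the trisubstituted alkene, which has no geometrical isomers, together with the two-carbon unit that becomes C2 and C3 of ring A.

## Alternatives that were turned down

**Alternative 1:** Ring A is taken from a preformed six-membered ring, cyclohex-2-en-1-one A2, and the bonds from C1 to the masked ketone carbon and from C2 to the prenyl CH2 are cut.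
- **Forward key step:** the lithium derivative of 2-[2,4,6-tris(methoxymethoxy)phenyl]-1,3-dithiane A1 would add in conjugate fashion to A2, and the enolate would be trapped in the same flask with bromide 3 to give trans ketone A3.
- **For:** three components are joined in one operation and the two substituents are vicinal by construction. Conjugate addition of aryl dithiane anions with enolate alkylation is an established reaction type, which the key step chosen here is not; on precedent this alternative is stronger.
- **Against:** A3 is a cyclohexanone, two oxidation levels below a phenol. Two dehydrogenations would be needed in the presence of sulfur, an electron-rich arene and an alkene. The dithiane must then be removed with thiophilic or oxidising reagents that the prenyl group and ring B tolerate poorly. The carbanion of A1 is flanked by two ortho acetals and is very hindered. Proton exchange in the β-branched enolate invites over-alkylation. The two stereocentres of A3 are made only to be destroyed.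
- **Comparison:** after its key step this route still needs aromatisation, unmasking, deprotection and ring B prenylation. The chosen route gives ring A directly as a phenol with the ketone free and has one step left after step 9.

**Alternative 2:** Ring B, not ring A, is built. The C1′–C2′ bond is cut, unfolding ring B into triketo ester A5, which is stored as 2-pyrone A4.
- **Forward key step:** a chelating metal alkoxide in alcohol would open A4 to A5. The methylene next to the aryl ketone would then attack the ester carbonyl in a Claisen condensation to give acylphloroglucinol A6.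
- **For:** it follows the biosynthetic logic, fixes the ring B prenyl position by the chain, and releases ring B without protecting groups. On ring B regiocontrol it is as strong as the chosen route, and on ring B deprotection it is stronger.
- **Against:** A4 already contains the 3-oxygenated 2-prenylbenzoyl unit, so the contiguous pattern of ring A, the real difficulty, must be solved separately beforehand. The carbon that becomes C3′ carries the prenyl chain α to the ester, which slows the Claisen closure. Re-lactonisation to A4 and aldol closure onto the aryl ketone then compete.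
- **Comparison:** the chosen route obtains the same ring B certainty from the two ortho-metalations (2 to 5 to 8) and in addition creates the ring A pattern in its key step. Alternative 2 would be longer once the ring A acyl donor and A4 are counted.

**Alternative 3:** Ring A is cut at C1–C6 and C2–C3 into furan A7 and aryl alkynone A8; the furan oxygen becomes the C3 hydroxyl.
- **Forward key step:** a Lewis acid would promote the [4+2] addition to the bridged adduct A9 and then open its oxygen bridge to phenol A10.
- **For:** it is the shortest route to ring A, and both stages (furan–alkyne cycloaddition, bridge opening to a phenol) are known reaction types. On step economy and precedent it is stronger than the chosen route.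
- **Against:** in A8 the CH2 between alkyne and alkene is propargylic, allylic and γ to the ketone, so isomerisation to allenyl or dienyl ketones is likely. Furan is a reluctant, reversible diene toward a singly activated internal alkyne. The forcing Lewis acid needed would also ionise the prenyl alkene and attack the aryl acetates. The hydroxyl position in A10 depends on which C–O bond of A9 ionises. The cation delocalised onto the alkyl-bearing C2 is favoured over the one on the acyl-bearing C1, but this is a selectivity, not a certainty. The acetates cannot pass through organometallic steps, so protecting-group changes add steps back, and ring B still lacks its prenyl group.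
- **Comparison:** the chosen route fixes the hydroxyl position by connectivity (the carbonyl carbon of 17 becomes C3), uses no Lewis acid, and keeps the prenyl CH2 out of an isomerisable position.

Key step: step 9

Remark on the chemistry: the target is achiral; the stereocentres in 10 and 19 form without control and are destroyed in steps 5 and 9. Prenyl = 3-methylbut-2-en-1-yl, MOM = methoxymethyl, SEM = 2-(trimethylsilyl)ethoxymethyl. The atoms of 17–20 are numbered as in ring A of the target.

## Route

Step 1
Reactants: 1 phloroglucinol (benzene-1,3,5-triol)
Product: 2 1,3,5-tris(methoxymethoxy)benzene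
Conditions: NaH, MOMCl, DMF, 0 °C → rt
Reagents that add atoms: chloromethyl methyl ether (MOMCl), COCCl
Why: Threefold O-alkylation of the phenoxides by the hard chloromethyl ether (Williamson-type acetal formation); NaH in DMF should keep phloroglucinol on the O-alkylation path and give the symmetric ether needed for directed metalation.

Step 2
Reactants: 2 1,3,5-tris(methoxymethoxy)benzene; 3 1-bromo-3-methylbut-2-ene (prenyl bromide)
Product: 5 1,3,5-tris(methoxymethoxy)-2-(3-methylbut-2-en-1-yl)benzene, via aryllithium 4 (not isolated)
Conditions: n-BuLi, THF, 0 °C; then 3, −78 °C → rt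
Reagents that add atoms: none
Why: Directed ortho-metalation: every ring hydrogen of 2 lies between two coordinating OMOM groups, so n-BuLi should give 4 cleanly. SN2 alkylation at the primary allylic carbon of 3 then places one prenyl group on ring B with no regiochemical choice.

Step 3
Reactants: 5 1,3,5-tris(methoxymethoxy)-2-(3-methylbut-2-en-1-yl)benzene; 6 N-methoxy-N-methylpropanamide
Product: 8 1-[2,4,6-tris(methoxymethoxy)-3-(3-methylbut-2-en-1-yl)phenyl]propan-1-one, via aryllithium 7 (not isolated)
Conditions: n-BuLi, THF, 0 °C; then 6, −78 → 0 °C; aq NH4Cl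
Reagents that add atoms: none
Why: Second directed ortho-metalation: the two remaining ring hydrogens of 5 are equivalent and each is flanked by two OMOM groups, so only 7 can form. Acylation by Weinreb amide 6 should stop at the ketone because the chelated tetrahedral adduct survives until work-up (Weinreb ketone synthesis).

Step 4
Reactants: 8 1-[2,4,6-tris(methoxymethoxy)-3-(3-methylbut-2-en-1-yl)phenyl]propan-1-one
Product: 10 2-hydroxy-1-[2,4,6-tris(methoxymethoxy)-3-(3-methylbut-2-en-1-yl)phenyl]propan-1-one (racemic), via potassium enolate 9 (not isolated)
Conditions: KN(SiMe3)2, THF, −78 °C; then 3-phenyl-2-(phenylsulfonyl)oxaziridine, −78 °C; aq NH4Cl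
Reagents that add atoms: 3-phenyl-2-(phenylsulfonyl)oxaziridine (Davis reagent), O=S(=O)(c1ccccc1)N1OC1c1ccccc1
Why: Enolate hydroxylation with an N-sulfonyloxaziridine (Davis oxidation): 8 can enolise only toward the ethyl group, and enolate 9 should take up the electrophilic oxygen at −78 °C, where the reagent does not touch the prenyl alkene. The new stereocentre forms racemic and is removed in step 5.

Step 5
Reactants: 10 2-hydroxy-1-[2,4,6-tris(methoxymethoxy)-3-(3-methylbut-2-en-1-yl)phenyl]propan-1-one
Product: 11 1-[2,4,6-tris(methoxymethoxy)-3-(3-methylbut-2-en-1-yl)phenyl]propane-1,2-dione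
Conditions: Dess–Martin periodinane, pyridine, CH2Cl2, 0 °C → rt
Reagents that add atoms: none
Why: Dess–Martin oxidation of a secondary α-hydroxy ketone should give the 1,2-diketone without C–C cleavage; pyridine buffers the acetic acid so the MOM ethers stay in place.

Step 6
Reactants: 12 2-methylbut-3-en-2-ol; 13 triethyl orthoacetate (1,1,1-triethoxyethane)
Product: 14 ethyl 5-methylhex-4-enoate
Conditions: 13 (excess), EtCO2H (cat.), 140 °C, EtOH distilled off
Reagents that add atoms: none
Why: Johnson–Claisen rearrangement: acid-catalysed exchange gives the mixed ketene acetal of 12, whose [3,3] shift forms the new C–C bond and the trisubstituted alkene. That alkene carries two methyl groups on one carbon and so has no E/Z isomers.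

Step 7
Reactants: 14 ethyl 5-methylhex-4-enoate
Product: 15 N-methoxy-N,5-dimethylhex-4-enamide
Conditions: Me(MeO)NH·HCl, i-PrMgCl, THF, −20 → 0 °C
Reagents that add atoms: N,O-dimethylhydroxylamine hydrochloride, CNOC.Cl
Why: Aminolysis of the ester by the magnesium amide formed from the hydroxylamine salt and i-PrMgCl (Weinreb amide synthesis); the isolated alkene is inert.

Step 8
Reactants: 15 N-methoxy-N,5-dimethylhex-4-enamide; 16 ethynylmagnesium bromide (HC≡CMgBr)
Product: 17 7-methyloct-6-en-1-yn-3-one
Conditions: 16 (THF solution), THF, −20 → 0 °C; poured into cold aq NaHSO4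
Reagents that add atoms: none
Why: Weinreb ketone synthesis with an alkynyl Grignard reagent: the chelated adduct prevents double addition. The inverse acidic quench protonates the released N,O-dimethylhydroxylamine before it can add to the terminal alkynone; 17 should be used soon after isolation.

Step 9
Reactants: 11 1-[2,4,6-tris(methoxymethoxy)-3-(3-methylbut-2-en-1-yl)phenyl]propane-1,2-dione; 17 7-methyloct-6-en-1-yn-3-one
Product: 21 [3-hydroxy-2-(3-methylbut-2-en-1-yl)phenyl][2,4,6-tris(methoxymethoxy)-3-(3-methylbut-2-en-1-yl)phenyl]methanone, via Michael adduct 18 (not isolated), via aldol adduct 19 (not isolated), via cyclohexadienone 20 (not isolated)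
Conditions: Cs2CO3 (1.5 equiv), DMSO, argon, 17 added slowly to 11 at rt, then 60 °C; aq NH4Cl
Reagents that add atoms: none
Why: Proposed new method: Cs2CO3 should deprotonate 11 at its only enolisable position, the methyl group acidified by the adjacent dicarbonyl, and this enolate should add to the unsubstituted alkyne terminus of 17 to form C5–C6 and, after protonation of the allenolate, enetrione 18, whose doubly activated C6 methylene gives a dienolate through which the C4=C5 geometry can equilibrate to the cis form needed for closure. The ketone enolate of 18 at C2, the methylene that carries the future prenyl chain, then attacks the inner carbonyl C1 in a 6-(enolendo)-exo-trig aldol addition that forms C1–C2 and closes ring A as 19; E1cB dehydration gives cross-conjugated dienone 20, and loss of a C6 proton gives the phenoxide of 21, an irreversible aromatisation that should pull the preceding equilibria forward. The closest known reaction types are base-mediated Michael–aldol and Michael–Claisen benzannulations of ketones and 1,3-dicarbonyl compounds with alkynones to give phenols, and Michael additions of 1,2-diketones to enones and nitroalkenes; a 1,2-diketone methyl group as donor toward an alkynone has not been shown. No stereocentre survives, since the two sp3 centres of 19 are lost on dehydration. Three points of selectivity matter. The donor must be 11 and not 17, which the higher acidity of the diketone methyl group should secure, helped by slow addition of 17 so that its self-condensation, a second addition of 18 to 17 and O-addition of the product phenoxide stay slow. The aldol must go to C1 and not to the aryl ketone, which would need a seven-membered ring and attack on a carbonyl screened by two ortho substituents. The position of the hydroxyl is fixed by connectivity, because the carbonyl carbon of 17 becomes C3 and its α-methylene becomes C2.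

Step 10
Reactants: 21 [3-hydroxy-2-(3-methylbut-2-en-1-yl)phenyl][2,4,6-tris(methoxymethoxy)-3-(3-methylbut-2-en-1-yl)phenyl]methanone
Product: 22 cudraphenone D, [3-hydroxy-2-(3-methylbut-2-en-1-yl)phenyl][2,4,6-trihydroxy-3-(3-methylbut-2-en-1-yl)phenyl]methanone
Conditions: dilute aq HCl (cat.), MeOH, rt → 40 °C, stopped at full conversion
Reagents that add atoms: none
Why: Acid-catalysed acetal exchange with methanol should cleave the three aryl MOM ethers, the two next to the carbonyl fastest. Dilute acid near room temperature is chosen so that protonation of the trisubstituted alkenes, which would lead to chromans, stays slow.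

## Compound list

1 | phloroglucinol (benzene-1,3,5-triol) | Oc1cc(O)cc(O)c1 | starting material
2 | 1,3,5-tris(methoxymethoxy)benzene | COCOc1cc(OCOC)cc(OCOC)c1 | intermediate
3 | 1-bromo-3-methylbut-2-ene (prenyl bromide) | CC(C)=CCBr | starting material
4 | [2,4,6-tris(methoxymethoxy)phenyl]lithium | [Li]c1c(OCOC)cc(OCOC)cc1OCOC | intermediate (not isolated)
5 | 1,3,5-tris(methoxymethoxy)-2-(3-methylbut-2-en-1-yl)benzene | COCOc1cc(OCOC)c(CC=C(C)C)c(OCOC)c1 | intermediate
6 | N-methoxy-N-methylpropanamide | CCC(=O)N(C)OC | starting material
7 | [2,4,6-tris(methoxymethoxy)-3-(3-methylbut-2-en-1-yl)phenyl]lithium | [Li]c1c(OCOC)cc(OCOC)c(CC=C(C)C)c1OCOC | intermediate (not isolated)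
8 | 1-[2,4,6-tris(methoxymethoxy)-3-(3-methylbut-2-en-1-yl)phenyl]propan-1-one | CCC(=O)c1c(OCOC)cc(OCOC)c(CC=C(C)C)c1OCOC | intermediate
9 | potassium 1-[2,4,6-tris(methoxymethoxy)-3-(3-methylbut-2-en-1-yl)phenyl]prop-1-en-1-olate (enolate geometry without consequence) | CC=C([O-])c1c(OCOC)cc(OCOC)c(CC=C(C)C)c1OCOC.[K+] | intermediate (not isolated)
10 | 2-hydroxy-1-[2,4,6-tris(methoxymethoxy)-3-(3-methylbut-2-en-1-yl)phenyl]propan-1-one (racemic) | CC(O)C(=O)c1c(OCOC)cc(OCOC)c(CC=C(C)C)c1OCOC | intermediate
11 | 1-[2,4,6-tris(methoxymethoxy)-3-(3-methylbut-2-en-1-yl)phenyl]propane-1,2-dione | CC(=O)C(=O)c1c(OCOC)cc(OCOC)c(CC=C(C)C)c1OCOC | intermediate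
12 | 2-methylbut-3-en-2-ol | C=CC(C)(C)O | starting material
13 | triethyl orthoacetate (1,1,1-triethoxyethane) | CCOC(C)(OCC)OCC | starting material
14 | ethyl 5-methylhex-4-enoate | CCOC(=O)CCC=C(C)C | intermediate
15 | N-methoxy-N,5-dimethylhex-4-enamide | CON(C)C(=O)CCC=C(C)C | intermediate
16 | ethynylmagnesium bromide | C#C[Mg]Br | starting material
17 | 7-methyloct-6-en-1-yn-3-one | C#CC(=O)CCC=C(C)C | intermediate
18 | 10-methyl-1-[2,4,6-tris(methoxymethoxy)-3-(3-methylbut-2-en-1-yl)phenyl]undeca-4,9-diene-1,2,6-trione (4E/4Z mixture) | CC(C)=CCCC(=O)C=CCC(=O)C(=O)c1c(OCOC)cc(OCOC)c(CC=C(C)C)c1OCOC | intermediate (not isolated)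
19 | 5-hydroxy-6-(3-methylbut-2-en-1-yl)-5-[2,4,6-tris(methoxymethoxy)-3-(3-methylbut-2-en-1-yl)benzoyl]cyclohex-2-en-1-one (mixture of diastereomers) | O=C1C=CCC(O)(C(=O)c2c(OCOC)cc(OCOC)c(CC=C(C)C)c2OCOC)C1CC=C(C)C | intermediate (not isolated)
20 | 2-(3-methylbut-2-en-1-yl)-3-[2,4,6-tris(methoxymethoxy)-3-(3-methylbut-2-en-1-yl)benzoyl]cyclohexa-2,5-dien-1-one | O=C1C=CCC(C(=O)c2c(OCOC)cc(OCOC)c(CC=C(C)C)c2OCOC)=C1CC=C(C)C | intermediate (not isolated)
21 | [3-hydroxy-2-(3-methylbut-2-en-1-yl)phenyl][2,4,6-tris(methoxymethoxy)-3-(3-methylbut-2-en-1-yl)phenyl]methanone | CC(C)=CCc1c(O)cccc1C(=O)c1c(OCOC)cc(OCOC)c(CC=C(C)C)c1OCOC | intermediate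
22 | cudraphenone D, [3-hydroxy-2-(3-methylbut-2-en-1-yl)phenyl][2,4,6-trihydroxy-3-(3-methylbut-2-en-1-yl)phenyl]methanone | CC(C)=CCc1c(O)cccc1C(=O)c1c(O)cc(O)c(CC=C(C)C)c1O | target

## Step count and risk

Total step count: 10. Longest linear sequence: 7 steps (1, 2, 3, 4, 5, 9, 10) from phloroglucinol 1; the alkynone branch (steps 6, 7, 8) joins at step 9.

**Step 9 (bears the label "Proposed new method:"; the main risk of the route).**
- What may go wrong: base-induced oligomerisation of 17 and self-aldol condensation of 11 may outrun the cross addition. The very acidic adduct 18 may add to a second molecule of 17. The sequence may stall at the delocalised dienolate of 18, in which C1 is no longer electrophilic, so that the aldol closure is too slow. The product phenoxide may add through oxygen to 17.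
- Fallback (known chemistry, ring A not built but bought): the fallback sets out from 5 and comes back to the route at 22. Commercial 3-hydroxybenzaldehyde is protected with MOMCl and i-Pr2NEt to give 3-(methoxymethoxy)benzaldehyde F1. The aldehyde is masked in the flask as its α-amino alkoxide with LiN(Me)CH2CH2NMe2 and lithiated with n-BuLi at C2, between the two directing groups. Alkylation with 3 then gives 3-(methoxymethoxy)-2-(3-methylbut-2-en-1-yl)benzaldehyde F2. Compound 5 is lithiated as in step 3 to 7, which is added to F2 at −78 °C to give [3-(methoxymethoxy)-2-(3-methylbut-2-en-1-yl)phenyl][2,4,6-tris(methoxymethoxy)-3-(3-methylbut-2-en-1-yl)phenyl]methanol F3. Dess–Martin oxidation gives [3-(methoxymethoxy)-2-(3-methylbut-2-en-1-yl)phenyl][2,4,6-tris(methoxymethoxy)-3-(3-methylbut-2-en-1-yl)phenyl]methanone F4. Acid methanolysis under the conditions of step 10 removes all four MOM groups and gives 22.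

**Step 8.**
- What may go wrong: conjugate addition of the liberated N,O-dimethylhydroxylamine to the terminal alkynone during the quench, and loss of the small, reactive alkynone by polymerisation or evaporation on concentration.
- Fallback: it sets out from 14 and comes back at 17. Reduction with i-Bu2AlH in CH2Cl2 at −78 °C gives 5-methylhex-4-enal F5. Addition of 16 gives 7-methyloct-6-en-1-yn-3-ol F6 (racemic), and oxidation with MnO2 gives 17. No amine is present at any stage, so the amine addition cannot occur.

**Step 10.**
- What may go wrong: acid-promoted cyclisation of either prenyl group onto its ortho hydroxyl (chroman formation), or addition of solvent to the alkenes, before the last MOM ether (para to the carbonyl) is cleaved.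
- Fallback (protecting group cleaved by fluoride instead of acid): it sets out from 1 and comes back at 22. NaH and SEMCl give 1,3,5-tris{[2-(trimethylsilyl)ethoxy]methoxy}benzene F7. Metalation and alkylation with 3 as in step 2 give 2-(3-methylbut-2-en-1-yl)-1,3,5-tris{[2-(trimethylsilyl)ethoxy]methoxy}benzene F8. Metalation and acylation with 6 as in step 3 give 1-[3-(3-methylbut-2-en-1-yl)-2,4,6-tris{[2-(trimethylsilyl)ethoxy]methoxy}phenyl]propan-1-one F9. Hydroxylation as in step 4 gives 2-hydroxy-1-[3-(3-methylbut-2-en-1-yl)-2,4,6-tris{[2-(trimethylsilyl)ethoxy]methoxy}phenyl]propan-1-one F10 (racemic). Oxidation as in step 5 gives 1-[3-(3-methylbut-2-en-1-yl)-2,4,6-tris{[2-(trimethylsilyl)ethoxy]methoxy}phenyl]propane-1,2-dione F11. Benzannulation with 17 as in step 9 gives [3-hydroxy-2-(3-methylbut-2-en-1-yl)phenyl][3-(3-methylbut-2-en-1-yl)-2,4,6-tris{[2-(trimethylsilyl)ethoxy]methoxy}phenyl]methanone F12. Bu4NF in warm THF then removes the three SEM groups and gives 22 without any acid.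

**Step 3.**
- What may go wrong: proton transfer to the hindered aryllithium 7 from the α-methylene of amide 6 (enolisation instead of addition), or competing removal of a benzylic–allylic proton of 5 during metalation, in both cases returning 5 or giving side products.
- Fallback: it sets out from 5 and comes back at 8. Aryllithium 7 is generated as before and added at −78 °C to propanal, a far better electrophile that should add faster than it is enolised. This gives 1-[2,4,6-tris(methoxymethoxy)-3-(3-methylbut-2-en-1-yl)phenyl]propan-1-ol F13 (racemic), and Dess–Martin oxidation gives 8.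

## Further compounds

F1 | step 9 | 3-(methoxymethoxy)benzaldehyde | COCOc1cccc(C=O)c1
F2 | step 9 | 3-(methoxymethoxy)-2-(3-methylbut-2-en-1-yl)benzaldehyde | COCOc1cccc(C=O)c1CC=C(C)C
F3 | step 9 | [3-(methoxymethoxy)-2-(3-methylbut-2-en-1-yl)phenyl][2,4,6-tris(methoxymethoxy)-3-(3-methylbut-2-en-1-yl)phenyl]methanol (racemic) | COCOc1cccc(C(O)c2c(OCOC)cc(OCOC)c(CC=C(C)C)c2OCOC)c1CC=C(C)C
F4 | step 9 | [3-(methoxymethoxy)-2-(3-methylbut-2-en-1-yl)phenyl][2,4,6-tris(methoxymethoxy)-3-(3-methylbut-2-en-1-yl)phenyl]methanone | COCOc1cccc(C(=O)c2c(OCOC)cc(OCOC)c(CC=C(C)C)c2OCOC)c1CC=C(C)C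
F5 | step 8 | 5-methylhex-4-enal | CC(C)=CCCC=O
F6 | step 8 | 7-methyloct-6-en-1-yn-3-ol (racemic) | C#CC(O)CCC=C(C)C
F7 | step 10 | 1,3,5-tris{[2-(trimethylsilyl)ethoxy]methoxy}benzene | C[Si](C)(C)CCOCOc1cc(OCOCC[Si](C)(C)C)cc(OCOCC[Si](C)(C)C)c1
F8 | step 10 | 2-(3-methylbut-2-en-1-yl)-1,3,5-tris{[2-(trimethylsilyl)ethoxy]methoxy}benzene | C[Si](C)(C)CCOCOc1cc(OCOCC[Si](C)(C)C)c(CC=C(C)C)c(OCOCC[Si](C)(C)C)c1
F9 | step 10 | 1-[3-(3-methylbut-2-en-1-yl)-2,4,6-tris{[2-(trimethylsilyl)ethoxy]methoxy}phenyl]propan-1-one | CCC(=O)c1c(OCOCC[Si](C)(C)C)cc(OCOCC[Si](C)(C)C)c(CC=C(C)C)c1OCOCC[Si](C)(C)C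
F10 | step 10 | 2-hydroxy-1-[3-(3-methylbut-2-en-1-yl)-2,4,6-tris{[2-(trimethylsilyl)ethoxy]methoxy}phenyl]propan-1-one (racemic) | CC(O)C(=O)c1c(OCOCC[Si](C)(C)C)cc(OCOCC[Si](C)(C)C)c(CC=C(C)C)c1OCOCC[Si](C)(C)C
F11 | step 10 | 1-[3-(3-methylbut-2-en-1-yl)-2,4,6-tris{[2-(trimethylsilyl)ethoxy]methoxy}phenyl]propane-1,2-dione | CC(=O)C(=O)c1c(OCOCC[Si](C)(C)C)cc(OCOCC[Si](C)(C)C)c(CC=C(C)C)c1OCOCC[Si](C)(C)C
F12 | step 10 | [3-hydroxy-2-(3-methylbut-2-en-1-yl)phenyl][3-(3-methylbut-2-en-1-yl)-2,4,6-tris{[2-(trimethylsilyl)ethoxy]methoxy}phenyl]methanone | CC(C)=CCc1c(O)cccc1C(=O)c1c(OCOCC[Si](C)(C)C)cc(OCOCC[Si](C)(C)C)c(CC=C(C)C)c1OCOCC[Si](C)(C)C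
F13 | step 3 | 1-[2,4,6-tris(methoxymethoxy)-3-(3-methylbut-2-en-1-yl)phenyl]propan-1-ol (racemic) | CCC(O)c1c(OCOC)cc(OCOC)c(CC=C(C)C)c1OCOC
A1 | alternative 1 | 2-[2,4,6-tris(methoxymethoxy)phenyl]-1,3-dithiane | COCOc1cc(OCOC)c(C2SCCCS2)c(OCOC)c1
A2 | alternative 1 | cyclohex-2-en-1-one | O=C1C=CCCC1
A3 | alternative 1 | trans-2-(3-methylbut-2-en-1-yl)-3-{2-[2,4,6-tris(methoxymethoxy)phenyl]-1,3-dithian-2-yl}cyclohexan-1-one (racemic, one enantiomer drawn) | O=C1CCC[C@@H](C2(c3c(OCOC)cc(OCOC)cc3OCOC)SCCCS2)[C@@H]1CC=C(C)C
A4 | alternative 2 | 4-hydroxy-6-{2-[3-(methoxymethoxy)-2-(3-methylbut-2-en-1-yl)phenyl]-2-oxoethyl}-3-(3-methylbut-2-en-1-yl)-2H-pyran-2-one | CC(C)=CCC1=C(O)C=C(CC(=O)c2cccc(OCOC)c2CC=C(C)C)OC1=O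
A5 | alternative 2 | methyl 7-[3-(methoxymethoxy)-2-(3-methylbut-2-en-1-yl)phenyl]-2-(3-methylbut-2-en-1-yl)-3,5,7-trioxoheptanoate (racemic) | COC(=O)C(CC=C(C)C)C(=O)CC(=O)CC(=O)c1cccc(OCOC)c1CC=C(C)C
A6 | alternative 2 | [3-(methoxymethoxy)-2-(3-methylbut-2-en-1-yl)phenyl][2,4,6-trihydroxy-3-(3-methylbut-2-en-1-yl)phenyl]methanone | CC(C)=CCc1c(OCOC)cccc1C(=O)c1c(O)cc(O)c(CC=C(C)C)c1O
A7 | alternative 3 | furan | c1ccoc1
A8 | alternative 3 | 6-methyl-1-(2,4,6-triacetoxyphenyl)hept-5-en-2-yn-1-one | CC(C)=CCC#CC(=O)c1c(OC(C)=O)cc(OC(C)=O)cc1OC(C)=O
A9 | alternative 3 | [3-(3-methylbut-2-en-1-yl)-7-oxabicyclo[2.2.1]hepta-2,5-dien-2-yl](2,4,6-triacetoxyphenyl)methanone (racemic) | O1C2C=CC1C(CC=C(C)C)=C2C(=O)c1c(OC(C)=O)cc(OC(C)=O)cc1OC(C)=O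
A10 | alternative 3 | [3-hydroxy-2-(3-methylbut-2-en-1-yl)phenyl](2,4,6-triacetoxyphenyl)methanone | CC(C)=CCc1c(O)cccc1C(=O)c1c(OC(C)=O)cc(OC(C)=O)cc1OC(C)=O
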